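## Structural features

The target is an unsymmetrical biflavanone. Each of its two 2-arylchroman-4-one units has a phloroglucinol-type ring A fused to a dihydropyranone ring C that carries ring B at C2 (positions of unit 2 are written with a double prime; its ring B is para-disubstituted). The units are joined by a single diaryl ether, from O3' of ring B of unit 1, which also bears the free 4'-hydroxyl, to the para carbon of ring B of unit 2. Ring A of unit 1 carries 5-OH and 7-OMe and ring A of unit 2 carries 5-OH and 7-OH, so the halves differ and the two arms of the diaryl ether must be told apart. The only stereocentres are C2 and C2'', both S. They are not adjacent to each other or to any other stereocentre and lie far apart across the diaryl ether, so neither can steer the other, and isomers differing at one centre will be nearly inseparable. Each C2–O1 bond is benzylic and β to the C4 ketone: base opens ring C by retro-oxa-Michael reaction (racemisation through the 2'-hydroxychalcone) and hydrogen on palladium can cleave it; the four phenols are electron-rich. The real difficulty is to set two remote, base-labile benzylic ether stereocentres with absolute control, late and under neutral conditions. The key step uses the fact that C2 in each unit is a benzylic CH bonded to O1 and para to an oxygen on ring B, and is linked to C3 through C4, C4a, C8a and O1. A carbene at C3 can therefore take a C2–H bond of a plain achiral benzyl aryl ether through a six-membered transition state, making C2–C3, ring C and the stereocentre at once, twice.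

## Logic of the disconnections

**16 ⇒ 15 ⇒ 14.** The O4'–CH2Ph bond and the O–Si bonds at O5, O5'' and O7'' are cut. Free phenols would quench a carbene by O–H insertion and would not survive enolate chemistry. Silicon on O5 and O5'' is essential because it places no C–H bond α to oxygen within reach of C3. Triisopropylsilyl is preferred to a smaller silyl group because it resists migration to an enolate oxygen and attack by the carbene. O7'' is silylated as well rather than benzylated, which saves a step and removes a needless activated benzylic ether. Benzyl stays on O4' because that oxygen must survive hot carbonate earlier. The demand is a non-basic fluoride source and a hydrogenolysis that stops before the C2–O1 bonds are touched.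

**14 ⇒ 13.** C2–C3 is cut in both units. Both rings C and both stereocentres vanish, and 13 is an achiral bis(benzyl aryl ether) with a diazoketone on each ring A. The forward step must choose one of two enantiotopic benzylic hydrogens at each site under catalyst control and must prefer insertion to attack on O1.

**13 ⇒ 11 (through 12).** The two C3=N2 units are removed, leaving two aryl methyl ketones. Methyl ketones are inert through the whole assembly and both are converted in one operation. The demand is clean twofold enolisation of hindered 2,6-dioxygenated aryl ketones without loss or shift of the silyl groups.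

**11 ⇒ 8 + 10.** The bond between O1'' and the benzylic carbon C2'' is cut. A neutral dehydrative etherification avoids base near the aryl silyl ethers and uses the one free, chelated hydroxyl of 10.

**8 ⇒ 7 ⇒ 4 + 6.** The benzylic alcohol of 8 is traced to the aldehyde of 7, and 7 is cut at the bond between O1 and the benzylic carbon C2. The two arms of 4 thus differ in oxidation level (alcohol and aldehyde). An ester as the second arm is rejected: it would have to be reduced after the first aryl ketone is in place, which no hydride does selectively. The only reduction run beside a ketone is that of an aldehyde, which is easy to keep selective.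

**4 ⇒ 2 + 3, and 2 ⇒ 1.** The diaryl ether is cut at the carbon that carries fluorine in 3, para to the formyl group that activates the displacement. The benzylic alcohol of 2 comes from the aldehyde of 1 before ether formation, so the two arms never share an oxidation level. The demand is that the phenoxide of 2 reacts and its benzylic hydroxyl does not.

**6 ⇒ 5 and 10 ⇒ 9.** O–Si bonds are cut. Silylation must stop when one hydroxyl ortho to the acetyl group is left; chelation of that last hydroxyl to the carbonyl provides the stop.

## Other disconnections considered

**Alternative 1:** The cut runs through ring B of unit 2 (C3'–C4' and C5'–C6' of that ring), so its six carbons come from a 2-pyrone and an ynol ether. Forward, the aryl ethynyl ether A1 and methyl coumalate A2 undergo an inverse-demand Diels–Alder reaction. The terminal alkyne carbon bonds to C6 of the pyrone and the oxygen-bearing carbon to C3, and decarboxylative aromatisation gives the para-aryloxybenzoate A3.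
- In favour: regiochemistry is fixed by polarisation, no fluoride displacement in hot carbonate is needed, and a thermal pericyclic step has few competing paths.
- Equal to the chosen plan: A3 has the two arms differentiated (ester and acetal), which matches the alcohol/aldehyde pair of 4.
- Against: the ring built is a plain para-disubstituted benzene that 3 supplies in one step. Aryl ethynyl ethers take several steps from a phenol and hydrate or polymerise easily. The step makes no ring C and no stereocentre, so the whole problem of C2 and C2'' remains for a second key step.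
- Comparison: structurally it addresses the periphery, mechanistically it is more certain than a carbene insertion, and in step economy it is several steps longer for the same downstream work.

**Alternative 2:** The cut removes ring A of unit 1 (C5–C6, C7–C8, C4a–C5). Forward, the diazoketone A4, an enantiopure dihydropyranone that already carries the complete unit 2, undergoes photochemical Wolff rearrangement. The ketene combines with methoxyacetylene A5 by [2+2] cycloaddition, four-electron ring opening and six-electron ring closure to give the phenol A6.
- Better than the chosen plan: 5-OH appears free and 7-OMe is placed by the polarisation of A5, so unit 1 needs no protecting group at O5 and ring A regiochemistry is mechanistically locked. No oxonium ylide pathway exists.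
- Equal: the neutral conditions leave C2 untouched.
- Against: only one ring A is built and no stereocentre. C2 of A4 and all of unit 2 must first be made by two separate asymmetric solutions. A4, an acyl diazomethane on a vinylogous ester, is itself hard to reach. A5 is volatile and unstable, and the free chelated phenol of unit 2 could trap the ketene.
- Comparison: it forms one ring against two rings and two stereocentres for the chosen step, and it is linear where the chosen plan is convergent.

**Alternative 3:** The cut is O1–C8a in both units. Forward, the dibromo tetraol A7 closes twice by intramolecular aryl ether formation on a zerovalent palladium catalyst with a bulky biaryl dialkylphosphine and a carbonate base, giving the bis(flavan-4-ol) A8. Only the C2 hydroxyls can close (six-membered ring); the C4 hydroxyls would give four-membered rings.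
- Better than the chosen plan: C2 is set beforehand in acyclic 1,3-diols by established asymmetric aldol and reduction methods and is carried with retention, since the C2–O bond is never broken. At the flavan-4-ol level C2 cannot racemise by ring opening. No diazo compound is handled, and all-benzyl protection allows one global hydrogenolysis.
- Equal: both closures are twofold and six-membered.
- Against: four stereocentres are built to keep two. A secondary benzylic alkoxide on palladium can undergo β-hydride elimination to a ketone instead of reductive elimination. After closure a double oxidation at C4 is still needed, and A7 requires two separate asymmetric sequences on different arms.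
- Comparison: it is stronger on stereochemical reliability and markedly weaker on step economy and redox economy.

Key step: step 9

Remark on materials: 1 is taken to be a catalogue compound.
Remark on stereochemistry: the route is written for the Rh2(PTTL)4 enantiomer that delivers the 2S configuration at both sites.

## Route

Step 1
Reactants: 1 4-(benzyloxy)-3-hydroxybenzaldehyde
Product: 2 2-(benzyloxy)-5-(hydroxymethyl)phenol
Conditions: NaBH4, MeOH/THF, 0 °C
Reagents that add atoms: none
Why: Borohydride reduction of an aryl aldehyde; doing it before ether formation means the two future arms never share an oxidation level.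

Step 2
Reactants: 2 2-(benzyloxy)-5-(hydroxymethyl)phenol; 3 4-fluorobenzaldehyde
Product: 4 4-[2-(benzyloxy)-5-(hydroxymethyl)phenoxy]benzaldehyde
Conditions: K2CO3, DMF, 100 °C
Reagents that add atoms: none
Why: Nucleophilic aromatic substitution (SNAr) through a Meisenheimer adduct stabilised by the para-formyl group; carbonate deprotonates only the phenol, so the benzylic hydroxyl is a spectator.

Step 3
Reactants: 5 2,6-dihydroxy-4-methoxyacetophenone
Product: 6 1-{2-hydroxy-4-methoxy-6-[(triisopropylsilyl)oxy]phenyl}ethanone
Conditions: TIPSCl (1.05 equiv), imidazole, DMF, 0 °C to rt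
Reagents that add atoms: chlorotriisopropylsilane, CC(C)[Si](Cl)(C(C)C)C(C)C
Why: Phenol silylation; after the first silylation the remaining hydroxyl is locked in a hydrogen bond to the acetyl oxygen, so the reaction should stop at the mono-ether.

Step 4
Reactants: 4 4-[2-(benzyloxy)-5-(hydroxymethyl)phenoxy]benzaldehyde; 6 1-{2-hydroxy-4-methoxy-6-[(triisopropylsilyl)oxy]phenyl}ethanone
Product: 7 4-{5-[(2-acetyl-5-methoxy-3-[(triisopropylsilyl)oxy]phenoxy)methyl]-2-(benzyloxy)phenoxy}benzaldehyde
Conditions: PPh3, DIAD, THF, 0 °C to rt
Reagents that add atoms: none
Why: Mitsunobu etherification of a primary benzylic alcohol with an acidic, chelated phenol; neutral conditions spare the aryl silyl ether and the aldehyde.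

Step 5
Reactants: 7 4-{5-[(2-acetyl-5-methoxy-3-[(triisopropylsilyl)oxy]phenoxy)methyl]-2-(benzyloxy)phenoxy}benzaldehyde
Product: 8 1-{2-[(4-(benzyloxy)-3-[4-(hydroxymethyl)phenoxy]phenyl)methoxy]-4-methoxy-6-[(triisopropylsilyl)oxy]phenyl}ethanone
Conditions: NaBH4 (one hydride equivalent), THF/MeOH, −20 °C
Reagents that add atoms: none
Why: Chemoselective borohydride reduction; an unhindered aryl aldehyde should be reduced far faster than a ketone flanked by two ortho oxygens on an electron-rich ring.

Step 6
Reactants: 9 2,4,6-trihydroxyacetophenone
Product: 10 1-{2-hydroxy-4,6-bis[(triisopropylsilyl)oxy]phenyl}ethanone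
Conditions: TIPSCl (2.1 equiv), imidazole, DMF, rt
Reagents that add atoms: chlorotriisopropylsilane, CC(C)[Si](Cl)(C(C)C)C(C)C
Why: Phenol silylation; the para hydroxyl and one ortho hydroxyl react, and the last ortho hydroxyl is held back by chelation to the acetyl group.

Step 7
Reactants: 8 1-{2-[(4-(benzyloxy)-3-[4-(hydroxymethyl)phenoxy]phenyl)methoxy]-4-methoxy-6-[(triisopropylsilyl)oxy]phenyl}ethanone; 10 1-{2-hydroxy-4,6-bis[(triisopropylsilyl)oxy]phenyl}ethanone
Product: 11 bis(methyl ketone): 1-{2-[(4-{5-[(2-acetyl-5-methoxy-3-[(triisopropylsilyl)oxy]phenoxy)methyl]-2-(benzyloxy)phenoxy}phenyl)methoxy]-4,6-bis[(triisopropylsilyl)oxy]phenyl}ethanone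
Conditions: PPh3, DIAD, THF, 0 °C to rt
Reagents that add atoms: none
Why: Second Mitsunobu etherification, on the para-aryloxybenzyl alcohol; the ketone, silyl ethers and first benzyl aryl ether are inert to the neutral redox couple.

Step 8
Reactants: 11 bis(methyl ketone)
Product: 13 bis(diazoketone) in which both acetyl groups of 11 have become diazoacetyl groups, via bis(trifluoroacetylketone) 12 (not isolated)
Conditions: LiN(SiMe3)2, THF, −78 °C; CF3CO2CH2CF3; then 4-acetamidobenzenesulfonyl azide, Et3N, H2O, MeCN, rt
Reagents that add atoms: 2,2,2-trifluoroethyl trifluoroacetate, O=C(OCC(F)(F)F)C(F)(F)F (its trifluoroacetyl groups stay only in 12); 4-acetamidobenzenesulfonyl azide, CC(=O)Nc1ccc(cc1)S(=O)(=O)N=[N+]=[N-]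
Why: Danheiser detrifluoroacetylative diazo transfer: kinetic enolisation and trifluoroacetylation give the activated 1,3-diketone, the sulfonyl azide transfers N2 to its central carbon, and the trifluoroacetyl group leaves as the N-acyl sulfonamide; the bulky silyl groups are chosen to resist oxygen-to-oxygen migration in the enolate.

Step 9
Reactants: 13 bis(diazoketone)
Product: 14 (2S,2''S)-4'-O-benzyl-5,5'',7''-tris-O-(triisopropylsilyl)-7-O-methyltetrahydroochnaflavone
Conditions: Rh2(PTTL)4 (dirhodium tetrakis[N-phthaloyl-tert-leucinate], 2 mol%, whichever enantiomer gives (2S,2''S)-14), CH2Cl2, 0 °C, slow addition of 13 at high dilution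
Reagents that add atoms: none
Why: Each diazoketone is decomposed by the divalent rhodium dimer with loss of N2 to an electrophilic rhodium carbene at C3, which takes a C2–H bond through a concerted, asynchronous three-centre transition state with hydride-transfer character. The closest known reaction type is the chiral dirhodium carboxylate-catalysed intramolecular C–H insertion of 2-alkoxyaryl diazoketones to chroman-4-ones. Each ring C closes by 1,6-insertion as a six-membered ring through the new C2–C3 bond; the usual five-membered mode is excluded because the atom at that distance is O1. Each C2 stereocentre is set by the catalyst, whose chiral pocket of four phthalimido-tert-leucinate ligands distinguishes the two enantiotopic benzylic hydrogens. The two sites are remote and react independently, so the same sense is expected at both. The step needs insertion to beat carbene attack on O1 (oxonium ylide, then 1,2-benzyl shift); the O1 lone pair is delocalised into the acyl-bearing ring A, and the C2–H bonds are benzylic, α to oxygen and para to an oxygen donor, hence strongly hydridic. O5, O5'' and O7'' carry silicon, so no other C–H α to oxygen lies within reach, and the O4' benzyl CH2 can only be reached intermolecularly, which slow addition suppresses together with carbene dimerisation. C3 ends as CH2 and the medium is neutral, so the new centres cannot epimerise or open.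

Step 10
Reactants: 14 (2S,2''S)-4'-O-benzyl-5,5'',7''-tris-O-(triisopropylsilyl)-7-O-methyltetrahydroochnaflavone
Product: 15 (2S,2''S)-4'-O-benzyl-7-O-methyltetrahydroochnaflavone
Conditions: Et3N·3HF (excess), THF, rt
Reagents that add atoms: none
Why: Fluoride cleavage of aryl silyl ethers; the reagent is weakly acidic rather than basic, so no phenoxide forms that could open ring C by retro-oxa-Michael reaction and racemise C2.

Step 11
Reactants: 15 (2S,2''S)-4'-O-benzyl-7-O-methyltetrahydroochnaflavone
Product: 16 7-O-methyltetrahydroochnaflavone, (2S,2''S)
Conditions: H2 (1 atm), Pd/C, EtOAc/MeOH, rt, stopped at full conversion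
Reagents that add atoms: none
Why: Catalytic hydrogenolysis of an aryl benzyl ether; exocyclic O–benzyl cleavage is much faster than cleavage of the ring C2–O1 bond or ketone reduction under neutral, low-pressure conditions.

## Compound list

1 | 4-(benzyloxy)-3-hydroxybenzaldehyde | O=Cc1ccc(OCc2ccccc2)c(O)c1 | starting material
2 | 2-(benzyloxy)-5-(hydroxymethyl)phenol | OCc1ccc(OCc2ccccc2)c(O)c1 | intermediate
3 | 4-fluorobenzaldehyde | O=Cc1ccc(F)cc1 | starting material
4 | 4-[2-(benzyloxy)-5-(hydroxymethyl)phenoxy]benzaldehyde | O=Cc1ccc(Oc2cc(CO)ccc2OCc2ccccc2)cc1 | intermediate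
5 | 2,6-dihydroxy-4-methoxyacetophenone | CC(=O)c1c(O)cc(OC)cc1O | starting material
6 | 1-{2-hydroxy-4-methoxy-6-[(triisopropylsilyl)oxy]phenyl}ethanone | CC(=O)c1c(O)cc(OC)cc1O[Si](C(C)C)(C(C)C)C(C)C | intermediate
7 | 4-{5-[(2-acetyl-5-methoxy-3-[(triisopropylsilyl)oxy]phenoxy)methyl]-2-(benzyloxy)phenoxy}benzaldehyde | CC(=O)c1c(OCc2ccc(OCc3ccccc3)c(Oc3ccc(C=O)cc3)c2)cc(OC)cc1O[Si](C(C)C)(C(C)C)C(C)C | intermediate
8 | 1-{2-[(4-(benzyloxy)-3-[4-(hydroxymethyl)phenoxy]phenyl)methoxy]-4-methoxy-6-[(triisopropylsilyl)oxy]phenyl}ethanone | CC(=O)c1c(OCc2ccc(OCc3ccccc3)c(Oc3ccc(CO)cc3)c2)cc(OC)cc1O[Si](C(C)C)(C(C)C)C(C)C | intermediate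
9 | 2,4,6-trihydroxyacetophenone | CC(=O)c1c(O)cc(O)cc1O | starting material
10 | 1-{2-hydroxy-4,6-bis[(triisopropylsilyl)oxy]phenyl}ethanone | CC(=O)c1c(O)cc(O[Si](C(C)C)(C(C)C)C(C)C)cc1O[Si](C(C)C)(C(C)C)C(C)C | intermediate
11 | bis(methyl ketone) of the bis(benzyl aryl ether) | CC(=O)c1c(OCc2ccc(OCc3ccccc3)c(Oc3ccc(COc4cc(O[Si](C(C)C)(C(C)C)C(C)C)cc(O[Si](C(C)C)(C(C)C)C(C)C)c4C(C)=O)cc3)c2)cc(OC)cc1O[Si](C(C)C)(C(C)C)C(C)C | intermediate
12 | bis(4,4,4-trifluoro-1,3-diketone), each acetyl of 11 trifluoroacetylated at its methyl carbon | FC(F)(F)C(=O)CC(=O)c1c(OCc2ccc(OCc3ccccc3)c(Oc3ccc(COc4cc(O[Si](C(C)C)(C(C)C)C(C)C)cc(O[Si](C(C)C)(C(C)C)C(C)C)c4C(=O)CC(=O)C(F)(F)F)cc3)c2)cc(OC)cc1O[Si](C(C)C)(C(C)C)C(C)C | intermediate (not isolated)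
13 | bis(diazoketone) of the bis(benzyl aryl ether) | COc1cc(O[Si](C(C)C)(C(C)C)C(C)C)c(C(=O)C=[N+]=[N-])c(c1)OCc1ccc(OCc2ccccc2)c(Oc2ccc(COc3cc(O[Si](C(C)C)(C(C)C)C(C)C)cc(O[Si](C(C)C)(C(C)C)C(C)C)c3C(=O)C=[N+]=[N-])cc2)c1 | intermediate
14 | (2S,2''S)-4'-O-benzyl-5,5'',7''-tris-O-(triisopropylsilyl)-7-O-methyltetrahydroochnaflavone | COc1cc(O[Si](C(C)C)(C(C)C)C(C)C)c2c(c1)O[C@H](c1ccc(OCc3ccccc3)c(Oc3ccc([C@@H]4CC(=O)c5c(O[Si](C(C)C)(C(C)C)C(C)C)cc(O[Si](C(C)C)(C(C)C)C(C)C)cc5O4)cc3)c1)CC2=O | intermediate
15 | (2S,2''S)-4'-O-benzyl-7-O-methyltetrahydroochnaflavone | COc1cc(O)c2c(c1)O[C@H](c1ccc(OCc3ccccc3)c(Oc3ccc([C@@H]4CC(=O)c5c(O)cc(O)cc5O4)cc3)c1)CC2=O | intermediate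
16 | 7-O-methyltetrahydroochnaflavone, (2S,2''S) | COc1cc(O)c2c(c1)O[C@H](c1ccc(O)c(Oc3ccc([C@@H]4CC(=O)c5c(O)cc(O)cc5O4)cc3)c1)CC2=O | target

## Step count and least certain steps

Total step count: 11. Longest linear sequence: 9 steps (1, 2, 4, 5, 7, 8, 9, 10, 11); steps 3 and 6 are one-step side branches.

**Step 9 (key step).** The most likely failures are attack of the carbene on the O1 lone pair followed by 1,2-shift of the electron-rich benzyl group, and incomplete discrimination of the enantiotopic hydrogens at one site. Because the centres are remote, molecules wrong at a single site would co-elute with the wanted isomer. The fallback replaces catalyst control by kinetic resolution and sets out from 13. Closure with achiral Rh2(OAc)4 gives the stereoisomer mixture of the protected bis-flavanone F1. Asymmetric transfer hydrogenation (RuCl(p-cymene)[(R,R)-TsDPEN] or its enantiomer, whichever reduces 2R-configured flavanone units on a monomeric model; HCO2H/Et3N) then turns every molecule containing a 2R unit into a flavan-4-ol. These are removed by polarity, and the unreduced diketone re-enters the route as 14. The same treatment can polish material from step 9 itself.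

**Step 8.** Silyl migration from O5 or O5'' to the enolate oxygen, or incomplete twofold acylation of the hindered enolates, may occur. The fallback is base-free and sets out from 11. Heating with Me2NCH(OMe)2 at 100 °C gives the bis(enaminone) F2. 4-Acetamidobenzenesulfonyl azide in MeCN at rt then adds across each enamine double bond and cycloreverts, releasing the diazoketone and a sulfonyl formamidine; the route is rejoined at 13.

**Step 4 (the same reasoning holds for step 7).** Ionisation of the activated para-benzyloxybenzyl oxyphosphonium ion, with C-alkylation of the electron-rich ring A, or sluggish reaction of the chelated phenol may occur. The fallback sets out from 4. SOCl2 in CH2Cl2 at 0 °C gives 4-[2-(benzyloxy)-5-(chloromethyl)phenoxy]benzaldehyde F3, which alkylates 6 under Williamson conditions (K2CO3, acetone, rt) and returns at 7.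

**Step 11.** Over-reduction may occur: hydrogenolysis of the benzylic C2–O1 bonds with ring opening, or reduction of a C4 ketone. The fallback sets out from 15 and removes the benzyl group without hydrogen, by BCl3 and pentamethylbenzene in CH2Cl2 at −78 °C (Lewis acid dealkylation with a cation scavenger). It arrives directly at 16 and makes no new compound.

**Step 2.** Substitution by the hindered ortho-benzyloxy phenoxide may be slow, allowing arylation at the benzylic hydroxyl or degradation of the aldehyde in hot carbonate. The fallback sets out from 2 and forms the diaryl ether by Chan–Lam coupling with (4-formylphenyl)boronic acid (Cu(OAc)2, pyridine, air, CH2Cl2, rt), which selects the phenol. It returns at 4 and makes no new compound.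

## Further compounds

F1 | step 9 | stereoisomer mixture of 4'-O-benzyl-5,5'',7''-tris-O-(triisopropylsilyl)-7-O-methyltetrahydroochnaflavone | COc1cc(O[Si](C(C)C)(C(C)C)C(C)C)c2c(c1)OC(c1ccc(OCc3ccccc3)c(Oc3ccc(C4CC(=O)c5c(O[Si](C(C)C)(C(C)C)C(C)C)cc(O[Si](C(C)C)(C(C)C)C(C)C)cc5O4)cc3)c1)CC2=O
F2 | step 8 | bis(enaminone), each acetyl of 11 converted into an (E)-3-(dimethylamino)prop-2-enoyl group | CN(C)/C=C/C(=O)c1c(OCc2ccc(OCc3ccccc3)c(Oc3ccc(COc4cc(O[Si](C(C)C)(C(C)C)C(C)C)cc(O[Si](C(C)C)(C(C)C)C(C)C)c4C(=O)/C=C/N(C)C)cc3)c2)cc(OC)cc1O[Si](C(C)C)(C(C)C)C(C)C
F3 | step 4 | 4-[2-(benzyloxy)-5-(chloromethyl)phenoxy]benzaldehyde | O=Cc1ccc(Oc2cc(CCl)ccc2OCc2ccccc2)cc1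
F0 | step 11 | none | none
F0 | step 2 | none | none
A1 | alternative 1 | 2-[4-(benzyloxy)-3-(ethynyloxy)phenyl]-1,3-dioxolane | C#COc1cc(C2OCCO2)ccc1OCc1ccccc1
A2 | alternative 1 | methyl coumalate (methyl 2-oxo-2H-pyran-5-carboxylate) | COC(=O)C1=COC(=O)C=C1
A3 | alternative 1 | methyl 4-[2-(benzyloxy)-5-(1,3-dioxolan-2-yl)phenoxy]benzoate | COC(=O)c1ccc(Oc2cc(C3OCCO3)ccc2OCc2ccccc2)cc1
A4 | alternative 2 | (2S)-6-(diazoacetyl)-2-aryl-2,3-dihydro-4H-pyran-4-one carrying the complete 7''-O-benzyl unit 2 | [N-]=[N+]=CC(=O)C1=CC(=O)C[C@H](O1)c1ccc(OCc2ccccc2)c(Oc2ccc([C@@H]3CC(=O)c4c(O)cc(OCc5ccccc5)cc4O3)cc2)c1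
A5 | alternative 2 | methoxyacetylene | COC#C
A6 | alternative 2 | di-O-benzyl 7-O-methyltetrahydroochnaflavone | COc1cc(O)c2c(c1)O[C@H](c1ccc(OCc3ccccc3)c(Oc3ccc([C@@H]4CC(=O)c5c(O)cc(OCc6ccccc6)cc5O4)cc3)c1)CC2=O
A7 | alternative 3 | dibromo tetraol, open form of A8 with Br at C8a and C8a'' and free hydroxyls at C2, C4, C2'' and C4'' | COc1cc(OCc2ccccc2)c(c(Br)c1)[C@@H](O)C[C@H](O)c1ccc(OCc2ccccc2)c(Oc2ccc([C@@H](O)C[C@H](O)c3c(Br)cc(OCc4ccccc4)cc3OCc3ccccc3)cc2)c1
A8 | alternative 3 | tetra-O-benzyl bis(flavan-4-ol) | COc1cc(OCc2ccccc2)c2c(c1)O[C@H](c1ccc(OCc3ccccc3)c(Oc3ccc([C@@H]4C[C@H](O)c5c(OCc6ccccc6)cc(OCc6ccccc6)cc5O4)cc3)c1)C[C@@H]2O
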